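## The problem

The target 21 is a trans-2,3-diaryl-2,3-dihydro-1-benzofuran. C2 (S) carries a 4-hydroxyphenyl group, C3 (S) a 3,5-dihydroxyphenyl group, and the fused benzene ring A has a free hydroxyl at C4 and a 2-(4-hydroxyphenyl)ethyl chain at C6. A synthesis must place three different aryl units around two adjacent sp3 carbons, fuse the oxygen heterocycle to a 1,3,5-substituted arene with the right regiochemistry, and give one enantiomer. The two stereocentres are linked: trans is the less strained arrangement, so a C2 centre set by asymmetric catalysis can direct C3, either by equilibration while C3 still bears an enolisable carbonyl or kinetically when a reagent approaches C3 on the face away from the C2 aryl group. Once C3 is doubly benzylic it can no longer be corrected. The 3,5-dioxygenated ring at C3 has a meta pattern that electrophilic substitution cannot deliver, so it must arrive as a preformed aryl nucleophile or be built de novo. The weakest bond is O1–C2, a benzylic ether para to a phenolic oxygen: acid ionises it and, once that phenol is free, base opens it through a quinone methide. The five oxidation-prone phenols therefore stay masked to the end and the C2 aryl group is kept electron-poor as long as possible. The feature that opens the route is that the O1–C2(aryl)–C3 unit fused to ring A at C3a and C7a is a flavanone with one carbon pushed out of the ring. If ring A carbon C4a of a flavanone shifts from C4 to C3, the pyranone contracts to this dihydrofuran, the flavanone C2 stereocentre becomes C2 of the target, and C4 remains on C3 as a carboxyl group that can be exchanged for the third aryl ring.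

## Retrosynthesis

**Unmasking (21 from 20 from 19).** The last cuts are four O–CH3 bonds and one O–S bond. Methyl ethers are the only phenol masks that survive aryllithium, BCl3, the oxidative key step and organozinc chemistry alike. The mesylate on the C2 aryl ring is removed first, from the fully methylated 19, where a cold amide base finds no other acidic site; this gives phenol 20. The Lewis-acid demethylation of 20 is then the only operation run on a free polyphenol. The forward steps must leave the O1–C2 bond and both stereocentres untouched.

**C3–aryl bond (19 from 15 and 18).** Cutting the bond between C3 and the 3,5-dimethoxyphenyl ring leaves a C3 carboxyl derivative, the N-acyloxyphthalimide 15, and the arylzinc chloride 18. The neighbouring options are weaker. A Friedel–Crafts bond to C3 would give the 2,4-dioxygenation pattern, and building the ring from the carboxyl carbon costs several extra steps. The decarboxylative coupling uses the carboxyl group that the key step leaves behind. It must form the bond on the face of the C3 radical opposite the C2 aryl group and must tolerate the aryl mesylate.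

**Activation (15 from 14 from 13).** Ester 13 is hydrolysed to acid 14 and re-esterified as the redox-active ester 15. Both operations must avoid bases, because deprotonation at C3 can expel the C7a phenoxide and open the ring.

**Key disconnection (13 from 11 via 12).** The C3–C3a bond of ester 13 is cut and C3a is reconnected to the ester carbon, which restores the six-membered ketone of flavanone 11. This trades a dihydrobenzofuran bearing two contiguous stereocentres for a flavanone with one, a compound class with reliable catalytic asymmetric entries. The forward reaction runs through enol ether 12. It has to make C4a migrate in preference to the C2 aryl group, avoid dehydrogenation to the flavone, and preserve C2. For that reason the C2 aryl group carries a mesyloxy substituent, not a methoxy substituent.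

**C2–aryl bond (11 from 8 and 10).** Cutting the C2–aryl bond of 11 gives the achiral chromone 8 and boronic acid 10. The alternative, cyclising a 2'-hydroxychalcone, is harder to render enantioselective. The conjugate addition sets the only stereocentre that needs external control and must run without base, since base equilibrates flavanones with chalcones.

**Ring A building blocks (8 from 6 from 5 from 2 and 3; 2 from 1; 10 from 9; 18 from 16).** Chromone 8 loses its C2 carbon to give hydroxy ketone 6, which comes from the dimethoxy ketone 5 by chelation-directed cleavage of one ortho methyl ether. The acetyl group of 5 is cut back to Weinreb amide 3 and aryllithium 4, generated from dihydroresveratrol trimethyl ether 2. Lithiation between the two methoxy groups is regiospecific, whereas Friedel–Crafts acylation would not distinguish the two electron-rich rings. Compound 2 is the hydrogenation product of commercial stilbene 1, boronic acid 10 is the mesylate of 9, and 18 is made from bromide 16 through Grignard reagent 17.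

## Roads not taken

**Alternative 1: benzannulation that builds ring A around C3.**
- Cut: ring A is split into the cyclobutenone A2, which carries the arylethyl chain, and the siloxyalkyne A3, which carries C3 and C2 with both aryl groups.
- Forward key step: heating the two should give the resorcinol monosilyl ether A1 by the Danheiser cascade (ring opening to a vinylketene, cycloaddition to the ynol ether, ring opening, six-electron closure).
- Merits: the regiochemistry of ring A is unambiguous, the two ring oxygens emerge differentiated, and all three aryl groups are in place before any ring exists. No bond has to be forced onto a congested C3 and no oxidant meets an electron-rich arene. In these respects it is better than the chosen plan.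
- Weak points: A3 is an acyclic ynol silyl ether with two adjacent stereocentres. It needs an enantio- and anti-selective construction plus an ester-to-ynolate homologation, and its 4-methoxybenzylic silyl ether can eliminate on heating.
- Furan closure: the C2 oxygen of A1 has the spatial arrangement of O1 in the target, so an invertive closure would give the cis isomer. Closure must therefore pass through the 4-methoxybenzylic cation, which discards the C2 carbinol centre and enters the acid-labile regime that the chosen plan avoids.
- Comparison: the chosen plan sets against it a single catalytic asymmetric step, catalogue aromatic building blocks and a much shorter precursor synthesis.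

**Alternative 2: resorcinol ring at C3 grown from an ynone.**
- Cut: the 3,5-dihydroxyphenyl ring is disconnected into the C3-bound ynone A5 and dimethyl malonate A6.
- Forward key step: the sodium salt of A6 adds to the ynone and the methyl ketone enolate closes onto a malonate ester, giving the resorcylate A4. Saponification and decarboxylation would follow.
- Merits: no organometallic coupling at C3, no dependence on the facial selectivity of a radical, and the two oxygens of that ring arrive free. If the nickel coupling of the chosen plan proved unworkable, this would be a genuine replacement for it.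
- Weak points: C3–H of A5 is benzylic, propargylic and vinylogously activated by the ketone. Under sodium malonate it can isomerise to the allenone, and the resulting anion can expel the C2 oxygen. A5 would itself be made from a C3 carboxylate of the kind the chosen key step delivers, by reduction, alkyne homologation and acylation. The alternative therefore does not remove the ring contraction and lengthens the endgame by several steps. It also keeps a methoxy group on the C2 aryl ring.
- Comparison: the chosen plan sets brevity (three steps from the ester to the 2,3-diaryl core) and base-free conditions against it.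

**Alternative 3: (2+2+2) cycloaddition forming both fused rings.**
- Cut: ring A and the dihydrofuran are disconnected together into the diyne A8 (an ethynyl ether on the C2 oxygen and a siloxyalkyne on C3) and the terminal alkyne A9.
- Forward key step: [Rh(cod)2]BF4 with a bisphosphine should join the three alkynes to give A7, forming C3a–C7a, C4–C5 and C6–C7.
- Merits: it is the most convergent of the four plans. Both rings form in one step, the stereocentres are set beforehand and are not touched, the C4 oxygen arrives as a fluoride-labile silyl ether, and the bulky siloxy group should steer the alkyne substituent to C6. In convergence and in avoiding both the oxidation and the radical coupling it is superior.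
- Weak points: A8 is a secondary benzylic alkynyl ether, a class that rearranges sigmatropically on gentle warming and hydrolyses readily. Making it as a single anti stereoisomer requires an enantiopure 1,2-diaryl propargylic alcohol, an ethynyl ether synthesis under strong base and a separate siloxyalkyne synthesis. The C6 regiochemistry rests on a steric argument only, and A9 can trimerise with itself.
- Comparison: the chosen plan sets against it stable intermediates, a key step of a known reaction type, and a precursor reached in six steps from catalogue compounds.

Key step: step 7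

## Assumptions

- (E)-3,4',5-Trimethoxystilbene (resveratrol trimethyl ether) 1 is taken as a catalogue compound.
- The (S)-bisphosphine in step 6 is taken to deliver the (S)-flavanone, by analogy with the sense of rhodium/biaryl-bisphosphine additions to six-membered cyclic enones. If the sense is opposite for this chromone, the (R)-ligand is used.

## Route

Step 1
Reactants: 1 (E)-3,4',5-trimethoxystilbene
Product: 2 dihydroresveratrol trimethyl ether (1,3-dimethoxy-5-[2-(4-methoxyphenyl)ethyl]benzene)
Conditions: H2 (1 atm), 10% Pd/C, EtOAc, rt
Reagents that add atoms: none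
Why: Heterogeneous hydrogenation of a 1,2-diarylethene is fast at ambient pressure and leaves aryl methyl ethers untouched; no stereocentre is formed.

Step 2
Reactants: 2 dihydroresveratrol trimethyl ether; 3 N-methoxy-N-methylacetamide
Product: 5 aryl methyl ketone 1-{2,6-dimethoxy-4-[2-(4-methoxyphenyl)ethyl]phenyl}ethan-1-one, via aryllithium 4 (not isolated)
Conditions: n-BuLi, THF, 0 °C to rt; then 3, −78 °C to rt; aq. NH4Cl
Reagents that add atoms: none
Why: Directed ortho-metalation: the position flanked by both methoxy groups is the kinetically most acidic site, and Weinreb acylation stops at the ketone because the chelated tetrahedral adduct survives until the quench.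

Step 3
Reactants: 5 aryl methyl ketone 1-{2,6-dimethoxy-4-[2-(4-methoxyphenyl)ethyl]phenyl}ethan-1-one
Product: 6 hydroxy ketone 1-{2-hydroxy-6-methoxy-4-[2-(4-methoxyphenyl)ethyl]phenyl}ethan-1-one
Conditions: BCl3 (1.2 equiv), CH2Cl2, −78 to 0 °C; H2O
Reagents that add atoms: none
Why: Chelation-controlled ether cleavage: BCl3 bound to the ketone removes one ortho methyl group only, the resulting aryloxyborane chelate deactivates the second ortho ether, and the remote anisole ether is inert at this temperature.

Step 4
Reactants: 6 hydroxy ketone 1-{2-hydroxy-6-methoxy-4-[2-(4-methoxyphenyl)ethyl]phenyl}ethan-1-one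
Product: 8 chromone 5-methoxy-7-[2-(4-methoxyphenyl)ethyl]-4H-chromen-4-one, via enaminone 7 (not isolated)
Conditions: Me2NCH(OMe)2, toluene, 100 °C; then conc. HCl, CH2Cl2, 40 °C
Reagents that add atoms: N,N-dimethylformamide dimethyl acetal, COC(OC)N(C)C
Why: Condensation of the methyl ketone with the amide acetal gives the enaminone, and acid closes the phenol onto the β-carbon with loss of dimethylamine (standard chromone synthesis from 2-hydroxyacetophenones).

Step 5
Reactants: 9 4-hydroxyphenylboronic acid
Product: 10 [4-(methanesulfonyloxy)phenyl]boronic acid
Conditions: MsCl, Et3N, THF, 0 °C; 1 M HCl work-up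
Reagents that add atoms: methanesulfonyl chloride, CS(=O)(=O)Cl
Why: O-Sulfonylation of the phenol; any B–O–S or boroxine species formed in passing are hydrolysed back to the boronic acid in the acidic aqueous work-up.

Step 6
Reactants: 8 chromone 5-methoxy-7-[2-(4-methoxyphenyl)ethyl]-4H-chromen-4-one; 10 [4-(methanesulfonyloxy)phenyl]boronic acid
Product: 11 flavanone 4-[(2S)-5-methoxy-7-[2-(4-methoxyphenyl)ethyl]-4-oxo-3,4-dihydro-2H-chromen-2-yl]phenyl methanesulfonate
Conditions: [Rh(OH)(cod)]2 (1.5 mol%), (S)-MeO-F12-BIPHEP (3.3 mol%), 10 (2 equiv), toluene/H2O, 40 °C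
Reagents that add atoms: none
Why: Hayashi–Miyaura asymmetric 1,4-addition to a chromone: the aryl–rhodium species adds to C2 on the enone face selected by the electron-poor atropisomeric bisphosphine (catalyst control of the C2 stereocentre) and water protonates the rhodium enolate. The base-free medium avoids the flavanone–chalcone equilibrium that would racemise C2, and the electron-poor ligand disfavours 1,2-addition to the product.

Step 7
Reactants: 11 flavanone 4-[(2S)-5-methoxy-7-[2-(4-methoxyphenyl)ethyl]-4-oxo-3,4-dihydro-2H-chromen-2-yl]phenyl methanesulfonate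
Product: 13 methyl (2S,3S)-4-methoxy-6-[2-(4-methoxyphenyl)ethyl]-2-[4-(methanesulfonyloxy)phenyl]-2,3-dihydro-1-benzofuran-3-carboxylate (2,3-trans), via methyl enol ether 12 (not isolated)
Conditions: PhI(OAc)2 (1.2 equiv), conc. H2SO4 (0.3 equiv), HC(OMe)3, rt; aq. NaHCO3
Reagents that add atoms: trimethyl orthoformate, COC(OC)OC
Why: Acid and the orthoformate convert the ketone of 11 into methyl enol ether 12, whose C3 is attacked by the trivalent-iodine electrophile PhI(OAc)+; methanol adds at C4 to give a 3-iodanyl ketal. Ring A carbon C4a, antiperiplanar to the C3–I bond, then shifts from C4 to C3 as iodobenzene departs, which forms the C3–C3a bond and leaves C4 as a dimethoxycarbenium ion that collapses to the methyl ester. The closest known reaction type is the oxidative ring contraction of flavanones to methyl trans-2-aryl-2,3-dihydrobenzofuran-3-carboxylates with PhI(OAc)2 or Tl(NO3)3 in trimethyl orthoformate, one of the 1,2-aryl shifts of aryl ketones induced by trivalent iodine or trivalent thallium. The dihydrofuran ring is not closed by cyclisation: it arises by ring contraction, a semipinacol-type 1,2-shift of an sp2 carbon through a phenonium-like bridged transition state inside the existing ring. The new stereocentre C3 is under substrate control from C2: the ester carbon is epimerisable under the acidic conditions (ortho ester/ketene acetal equilibrium) and should settle trans to the C2 aryl group, the thermodynamically preferred arrangement. The step needs migration of C4a in preference to migration of the C2 aryl group (isoflavone), to loss of the C2 hydrogen (flavone) and to ionisation of the O1–C2 bond (racemisation). The two oxygen donors ortho to C4a (5-OMe and O1) raise the migratory aptitude of ring A, while the mesyloxy group lowers that of the C2 aryl group and destabilises cationic character at C2, so the (S) configuration from step 6 should be carried through.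

Step 8
Reactants: 13 methyl (2S,3S)-4-methoxy-6-[2-(4-methoxyphenyl)ethyl]-2-[4-(methanesulfonyloxy)phenyl]-2,3-dihydro-1-benzofuran-3-carboxylate
Product: 14 (2S,3S)-4-methoxy-6-[2-(4-methoxyphenyl)ethyl]-2-[4-(methanesulfonyloxy)phenyl]-2,3-dihydro-1-benzofuran-3-carboxylic acid
Conditions: Me3SnOH (6 equiv), ClCH2CH2Cl, 80 °C; 1 M HCl wash
Reagents that add atoms: trimethyltin hydroxide, C[Sn](C)(C)O
Why: Trimethyltin hydroxide cleaves methyl esters under near-neutral conditions, which avoids hydroxide or alkoxide bases that could deprotonate C3 and expel the C7a phenoxide (ring opening) or attack the mesylate; any epimerisation at C3 returns to the trans acid.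

Step 9
Reactants: 14 (2S,3S)-4-methoxy-6-[2-(4-methoxyphenyl)ethyl]-2-[4-(methanesulfonyloxy)phenyl]-2,3-dihydro-1-benzofuran-3-carboxylic acid
Product: 15 1,3-dioxo-1,3-dihydro-2H-isoindol-2-yl (2S,3S)-4-methoxy-6-[2-(4-methoxyphenyl)ethyl]-2-[4-(methanesulfonyloxy)phenyl]-2,3-dihydro-1-benzofuran-3-carboxylate
Conditions: N-hydroxyphthalimide, iPrN=C=NiPr, CH2Cl2, 0 °C to rt
Reagents that add atoms: N-hydroxyphthalimide, O=C1c2ccccc2C(=O)N1O
Why: Carbodiimide esterification gives the redox-active N-acyloxyphthalimide; no amine base is added, so the now more acidic C3–H is not removed.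

Step 10
Reactants: 16 1-bromo-3,5-dimethoxybenzene
Product: 18 (3,5-dimethoxyphenyl)zinc chloride (titrated THF solution containing LiCl), via Grignard reagent 17 (not isolated)
Conditions: Mg, LiCl, THF, rt; then ZnCl2, THF, 0 °C to rt
Reagents that add atoms: zinc chloride, Cl[Zn]Cl
Why: LiCl-assisted magnesium insertion into the aryl bromide followed by transmetalation to zinc gives the arylzinc chloride required for a Negishi-type coupling.

Step 11
Reactants: 15 1,3-dioxo-1,3-dihydro-2H-isoindol-2-yl (2S,3S)-4-methoxy-6-[2-(4-methoxyphenyl)ethyl]-2-[4-(methanesulfonyloxy)phenyl]-2,3-dihydro-1-benzofuran-3-carboxylate; 18 (3,5-dimethoxyphenyl)zinc chloride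
Product: 19 4-[(2S,3S)-3-(3,5-dimethoxyphenyl)-4-methoxy-6-[2-(4-methoxyphenyl)ethyl]-2,3-dihydro-1-benzofuran-2-yl]phenyl methanesulfonate (2,3-trans)
Conditions: NiCl2(dme) (20 mol%), 4,4'-di-tert-butyl-2,2'-bipyridine (40 mol%), 18 (3 equiv), THF/DMF, rt
Reagents that add atoms: none
Why: Nickel-catalysed decarboxylative Negishi arylation of a redox-active ester: electron transfer from a low-valent aryl–nickel species releases CO2 and the benzylic C3 radical, which is captured by aryl–nickel and reductively eliminated. The planar radical is approached on the face opposite the C2 aryl group, which sets C3 trans under substrate control, and the aryl mesylate is inert to bipyridine-ligated nickel at room temperature.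

Step 12
Reactants: 19 4-[(2S,3S)-3-(3,5-dimethoxyphenyl)-4-methoxy-6-[2-(4-methoxyphenyl)ethyl]-2,3-dihydro-1-benzofuran-2-yl]phenyl methanesulfonate
Product: 20 4-[(2S,3S)-3-(3,5-dimethoxyphenyl)-4-methoxy-6-[2-(4-methoxyphenyl)ethyl]-2,3-dihydro-1-benzofuran-2-yl]phenol
Conditions: LiN(iPr)2 (3 equiv), THF, −78 °C; aq. NH4Cl at −78 °C
Reagents that add atoms: none
Why: Base-induced cleavage of an aryl mesylate: deprotonation of the S-methyl group and elimination release the phenoxide and sulfene, which the amide base captures. At −78 °C no ring C–H is acidic enough to compete, and the phenoxide is protonated cold before it can open the O1–C2 bond through a quinone methide.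

Step 13
Reactants: 20 4-[(2S,3S)-3-(3,5-dimethoxyphenyl)-4-methoxy-6-[2-(4-methoxyphenyl)ethyl]-2,3-dihydro-1-benzofuran-2-yl]phenol
Product: 21 5-[(2S,3S)-4-hydroxy-2-(4-hydroxyphenyl)-6-[2-(4-hydroxyphenyl)ethyl]-2,3-dihydro-1-benzofuran-3-yl]benzene-1,3-diol (target)
Conditions: BBr3 (10 equiv), CH2Cl2, −78 to 0 °C; MeOH then H2O
Reagents that add atoms: none
Why: Lewis-acid cleavage of the four aryl methyl ethers: the phenol on the C2 aryl ring is tied up as an aryloxyborane, a far weaker donor than a methoxy group, which limits ionisation of the O1–C2 bond; C3 has no pathway for epimerisation, so both centres should be retained.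

## Compound list

1 | (E)-3,4',5-trimethoxystilbene (resveratrol trimethyl ether) | COc1ccc(/C=C/c2cc(OC)cc(OC)c2)cc1 | starting material
2 | dihydroresveratrol trimethyl ether (1,3-dimethoxy-5-[2-(4-methoxyphenyl)ethyl]benzene) | COc1ccc(CCc2cc(OC)cc(OC)c2)cc1 | intermediate
3 | N-methoxy-N-methylacetamide | CON(C)C(C)=O | starting material
4 | {2,6-dimethoxy-4-[2-(4-methoxyphenyl)ethyl]phenyl}lithium | [Li]c1c(OC)cc(CCc2ccc(OC)cc2)cc1OC | intermediate (not isolated)
5 | 1-{2,6-dimethoxy-4-[2-(4-methoxyphenyl)ethyl]phenyl}ethan-1-one | COc1ccc(CCc2cc(OC)c(C(C)=O)c(OC)c2)cc1 | intermediate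
6 | 1-{2-hydroxy-6-methoxy-4-[2-(4-methoxyphenyl)ethyl]phenyl}ethan-1-one | COc1ccc(CCc2cc(O)c(C(C)=O)c(OC)c2)cc1 | intermediate
7 | (E)-3-(dimethylamino)-1-{2-hydroxy-6-methoxy-4-[2-(4-methoxyphenyl)ethyl]phenyl}prop-2-en-1-one | COc1ccc(CCc2cc(O)c(C(=O)/C=C/N(C)C)c(OC)c2)cc1 | intermediate (not isolated)
8 | 5-methoxy-7-[2-(4-methoxyphenyl)ethyl]-4H-chromen-4-one | COc1ccc(CCc2cc(OC)c3c(c2)occc3=O)cc1 | intermediate
9 | 4-hydroxyphenylboronic acid | OB(O)c1ccc(O)cc1 | starting material
10 | [4-(methanesulfonyloxy)phenyl]boronic acid | CS(=O)(=O)Oc1ccc(B(O)O)cc1 | intermediate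
11 | 4-[(2S)-5-methoxy-7-[2-(4-methoxyphenyl)ethyl]-4-oxo-3,4-dihydro-2H-chromen-2-yl]phenyl methanesulfonate | COc1ccc(CCc2cc(OC)c3c(c2)O[C@H](c2ccc(OS(C)(=O)=O)cc2)CC3=O)cc1 | intermediate
12 | 4-[(2S)-4,5-dimethoxy-7-[2-(4-methoxyphenyl)ethyl]-2H-chromen-2-yl]phenyl methanesulfonate | COc1ccc(CCc2cc(OC)c3c(c2)O[C@H](c2ccc(OS(C)(=O)=O)cc2)C=C3OC)cc1 | intermediate (not isolated)
13 | methyl (2S,3S)-4-methoxy-6-[2-(4-methoxyphenyl)ethyl]-2-[4-(methanesulfonyloxy)phenyl]-2,3-dihydro-1-benzofuran-3-carboxylate (trans) | COc1ccc(CCc2cc(OC)c3c(c2)O[C@H](c2ccc(OS(C)(=O)=O)cc2)[C@H]3C(=O)OC)cc1 | intermediate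
14 | (2S,3S)-4-methoxy-6-[2-(4-methoxyphenyl)ethyl]-2-[4-(methanesulfonyloxy)phenyl]-2,3-dihydro-1-benzofuran-3-carboxylic acid (trans) | COc1ccc(CCc2cc(OC)c3c(c2)O[C@H](c2ccc(OS(C)(=O)=O)cc2)[C@H]3C(=O)O)cc1 | intermediate
15 | 1,3-dioxo-1,3-dihydro-2H-isoindol-2-yl (2S,3S)-4-methoxy-6-[2-(4-methoxyphenyl)ethyl]-2-[4-(methanesulfonyloxy)phenyl]-2,3-dihydro-1-benzofuran-3-carboxylate (trans) | COc1ccc(CCc2cc(OC)c3c(c2)O[C@H](c2ccc(OS(C)(=O)=O)cc2)[C@H]3C(=O)ON2C(=O)c4ccccc4C2=O)cc1 | intermediate
16 | 1-bromo-3,5-dimethoxybenzene | COc1cc(Br)cc(OC)c1 | starting material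
17 | (3,5-dimethoxyphenyl)magnesium bromide | COc1cc([Mg]Br)cc(OC)c1 | intermediate (not isolated)
18 | (3,5-dimethoxyphenyl)zinc chloride | COc1cc([Zn]Cl)cc(OC)c1 | intermediate (used as solution)
19 | 4-[(2S,3S)-3-(3,5-dimethoxyphenyl)-4-methoxy-6-[2-(4-methoxyphenyl)ethyl]-2,3-dihydro-1-benzofuran-2-yl]phenyl methanesulfonate (trans) | COc1ccc(CCc2cc(OC)c3c(c2)O[C@H](c2ccc(OS(C)(=O)=O)cc2)[C@H]3c2cc(OC)cc(OC)c2)cc1 | intermediate
20 | 4-[(2S,3S)-3-(3,5-dimethoxyphenyl)-4-methoxy-6-[2-(4-methoxyphenyl)ethyl]-2,3-dihydro-1-benzofuran-2-yl]phenol (trans) | COc1ccc(CCc2cc(OC)c3c(c2)O[C@H](c2ccc(O)cc2)[C@H]3c2cc(OC)cc(OC)c2)cc1 | intermediate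
21 | 5-[(2S,3S)-4-hydroxy-2-(4-hydroxyphenyl)-6-[2-(4-hydroxyphenyl)ethyl]-2,3-dihydro-1-benzofuran-3-yl]benzene-1,3-diol (trans) | Oc1ccc(CCc2cc(O)c3c(c2)O[C@H](c2ccc(O)cc2)[C@H]3c2cc(O)cc(O)c2)cc1 | target

## Step count and risk assessment

Total: 13 steps. Longest linear sequence: 11 steps (1–4, 6–9, 11–13) from 1. Steps 5 and 10 are one-step side branches.

**Step 7 (key step).**
- What may go wrong: oxidation may take other courses, namely dehydrogenation to the flavone, migration of the C2 aryl group, or attack of the iodine reagent on the electron-rich anisole ring or ring A. Acid-promoted opening toward the chalcone could also erode the configuration at C2.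
- Fallback: the same ring contraction is made by a Wolff rearrangement, with no oxidant present. Setting out from flavanone 11, the ketone enolate (LiN(SiMe3)2, THF, −78 °C) is acylated with 2,2,2-trifluoroethyl trifluoroacetate to the 3-(trifluoroacetyl)flavanone F1. Detrifluoroacetylative diazo transfer with methanesulfonyl azide and Et3N then gives the 3-diazoflavanone F2. Irradiation of F2 in methanol shifts C4a from C4 to C3 through the carbene/ketene, and methanol traps the ketene. After C3 has equilibrated to trans the sequence rejoins the route at ester 13.
- The enolate must be kept at −78 °C, so that it does not open to the chalcone.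

**Step 11.**
- What may go wrong: capture of the hindered benzylic C3 radical may be inefficient (dimerisation or hydrogen abstraction), the nickel alkyl may undergo β-hydride elimination toward the aromatic benzofuran, or facial selectivity may be incomplete.
- Fallback: the radical is generated oxidatively from the free acid. Setting out from acid 14 and bromide 16, a metallaphotoredox decarboxylative arylation (Ir[dF(CF3)ppy]2(dtbbpy)PF6, NiCl2(dme), 4,4'-di-tert-butyl-2,2'-bipyridine, Cs2CO3, DMF, blue light) returns to the route at 19. It needs neither step 9 nor step 10.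
- A minor cis isomer would be removed by chromatography in either variant.

**Step 6.**
- What may go wrong: addition to the electron-rich 5-methoxychromone may be slow, the electron-poor boronic acid may protodeboronate, or enantioselectivity may be insufficient.
- Fallback: asymmetric induction is given up in favour of separation. Setting out from chromone 8 and boronic acid 10, a non-selective conjugate addition (Pd(OCOCF3)2, 2,2'-bipyridine, aqueous dichloroethane) gives the racemic flavanone F3. Preparative chromatography on a chiral stationary phase resolves it and returns the (S)-enantiomer to the route as 11.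

**Step 13.**
- What may go wrong: the Lewis acid may ionise the O1–C2 bond (ring opening, epimerisation at C2), or ether cleavage may be incomplete.
- Fallback: the order of the last two steps is inverted, so that the demethylation runs while the C2 aryl group is still deactivated. Setting out from 19, BBr3 in CH2Cl2 gives the tetraphenol mesylate F4. Excess LiN(iPr)2 in THF at −78 °C then removes the mesylate and arrives at the target 21.

## Further compounds

F1 | step 7 | 4-[(2S)-5-methoxy-7-[2-(4-methoxyphenyl)ethyl]-4-oxo-3-(trifluoroacetyl)-3,4-dihydro-2H-chromen-2-yl]phenyl methanesulfonate (C3 enolisable, not defined) | COc1ccc(CCc2cc(OC)c3c(c2)O[C@H](c2ccc(OS(C)(=O)=O)cc2)C(C(=O)C(F)(F)F)C3=O)cc1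
F2 | step 7 | 4-[(2R)-3-diazo-5-methoxy-7-[2-(4-methoxyphenyl)ethyl]-4-oxo-3,4-dihydro-2H-chromen-2-yl]phenyl methanesulfonate (same spatial arrangement at C2 as 11; descriptor changes by priority) | COc1ccc(CCc2cc(OC)c3c(c2)O[C@H](c2ccc(OS(C)(=O)=O)cc2)C(=[N+]=[N-])C3=O)cc1
F0 | step 11 | none | none
F3 | step 6 | racemic 4-{5-methoxy-7-[2-(4-methoxyphenyl)ethyl]-4-oxo-3,4-dihydro-2H-chromen-2-yl}phenyl methanesulfonate | COc1ccc(CCc2cc(OC)c3c(c2)OC(c2ccc(OS(C)(=O)=O)cc2)CC3=O)cc1
F4 | step 13 | 4-[(2S,3S)-3-(3,5-dihydroxyphenyl)-4-hydroxy-6-[2-(4-hydroxyphenyl)ethyl]-2,3-dihydro-1-benzofuran-2-yl]phenyl methanesulfonate (trans) | Oc1ccc(CCc2cc(O)c3c(c2)O[C@H](c2ccc(OS(C)(=O)=O)cc2)[C@H]3c2cc(O)cc(O)c2)cc1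
A1 | alternative 1 | 2-[anti-2-(tert-butyldimethylsilyloxy)-1-(3,5-dimethoxyphenyl)-2-(4-methoxyphenyl)ethyl]-5-[2-(4-methoxyphenyl)ethyl]-3-(triisopropylsilyloxy)phenol | COc1ccc(CCc2cc(O)c([C@H](c3cc(OC)cc(OC)c3)[C@H](O[Si](C)(C)C(C)(C)C)c3ccc(OC)cc3)c(O[Si](C(C)C)(C(C)C)C(C)C)c2)cc1
A2 | alternative 1 | 3-[2-(4-methoxyphenyl)ethyl]cyclobut-2-en-1-one | COc1ccc(CCC2=CC(=O)C2)cc1
A3 | alternative 1 | {[anti-4-(tert-butyldimethylsilyloxy)-3-(3,5-dimethoxyphenyl)-4-(4-methoxyphenyl)but-1-yn-1-yl]oxy}tri(propan-2-yl)silane (configured as in A1) | CC(C)[Si](OC#C[C@H](c1cc(OC)cc(OC)c1)[C@H](O[Si](C)(C)C(C)(C)C)c1ccc(OC)cc1)(C(C)C)C(C)C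
A4 | alternative 2 | methyl 2,4-dihydroxy-6-{trans-4-methoxy-2-(4-methoxyphenyl)-6-[2-(4-methoxyphenyl)ethyl]-2,3-dihydro-1-benzofuran-3-yl}benzoate (C2 and C3 as in the target) | COc1ccc(CCc2cc(OC)c3c(c2)O[C@H](c2ccc(OC)cc2)[C@H]3c2cc(O)cc(O)c2C(=O)OC)cc1
A5 | alternative 2 | 4-{trans-4-methoxy-2-(4-methoxyphenyl)-6-[2-(4-methoxyphenyl)ethyl]-2,3-dihydro-1-benzofuran-3-yl}but-3-yn-2-one (C2 and C3 as in the target) | COc1ccc(CCc2cc(OC)c3c(c2)O[C@H](c2ccc(OC)cc2)[C@H]3C#CC(C)=O)cc1
A6 | alternative 2 | dimethyl malonate | COC(=O)CC(=O)OC
A7 | alternative 3 | (2S,3S)-3-(3,5-dimethoxyphenyl)-2-(4-methoxyphenyl)-6-[2-(4-methoxyphenyl)ethyl]-4-(triisopropylsilyloxy)-2,3-dihydro-1-benzofuran | COc1ccc(CCc2cc(O[Si](C(C)C)(C(C)C)C(C)C)c3c(c2)O[C@H](c2ccc(OC)cc2)[C@H]3c2cc(OC)cc(OC)c2)cc1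
A8 | alternative 3 | {[anti-3-(3,5-dimethoxyphenyl)-4-(ethynyloxy)-4-(4-methoxyphenyl)but-1-yn-1-yl]oxy}tri(propan-2-yl)silane (configured as in A7) | C#CO[C@H](c1ccc(OC)cc1)[C@H](C#CO[Si](C(C)C)(C(C)C)C(C)C)c1cc(OC)cc(OC)c1
A9 | alternative 3 | 4-(4-methoxyphenyl)but-1-yne | C#CCCc1ccc(OC)cc1
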